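**Retrosynthetic overview**
- The target comes from a bridged isoxazoline-butenolide: the isoxazoline (C1=N–O–C9) is a masked C1-ketone/C9-carbinol aldol and is opened last by N–O reduction.
- The ten-membered ring and the butenolide come from one seco (Z)-enal/(Z)-β-iodo enoate. An intramolecular Nozaki–Hiyama–Kishi vinylation makes C6–C7 (the bond a germacrene cyclase makes from farnesyl C1 and C10), and the C6 alkoxide then closes the 12,6-lactone in the same flask.
- The seco compound comes from a nerol-derived nitrile oxide (C1–C6, C15) and an iodo-dienyl carbinol (C7–C14); a magnesium-alkoxide-directed [3+2] cycloaddition sets C9 and C10 from C8.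
- The carbinol comes from a γ-hydroxy ynoate by anti iodide/formaldehyde halo-aldol (C13 and the vinyl iodide); the ynoate comes from crotonaldehyde and methyl propiolate by catalytic asymmetric alkynylation (C8).
- Ring order: isoxazoline (temporary), then ten-membered carbocycle, then butenolide, then the isoxazoline is opened.

Assumption: germacrane numbering is used for the target (C1 ketone, C6 lactone carbinol, C8 methacrylate, C9 OH, C10 CH–CH3, C12 lactone C=O, C13 CH2OAc), and the ProPhenol antipode in step 4 is the one that delivers the (S)-carbinol (both antipodes are commercial).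

**Route**

Step 1
Reactants: 1 nerol
Product: 2 neryl triethylsilyl ether (triethyl{[(2Z)-3,7-dimethylocta-2,6-dien-1-yl]oxy}silane)
Conditions: TESCl, imidazole, CH2Cl2, 0 °C
Reagents that add atoms: chlorotriethylsilane CC[Si](CC)(CC)Cl
Why: Imidazole-promoted silylation of the primary allylic alcohol; TES is chosen because it is orthogonal to the later acetate and methacrylate and can be oxidised off directly in step 9.

Step 2
Reactants: 2 neryl triethylsilyl ether
Product: 4 (4Z)-4-methyl-6-(triethylsilyloxy)hex-4-enal, via secondary ozonide 3 (not isolated)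
Conditions: O3 (1.0 equiv, Sudan Red 7B end point), CH2Cl2, −78 °C; then Me2S, −78 °C → rt
Reagents that add atoms: ozone [O-][O+]=O
Why: Criegee ozonolysis with reductive work-up; the distal trisubstituted alkene is more electron-rich than the 2,3-alkene (deactivated by the allylic C–O bond), so one equivalent of ozone cleaves it selectively and the Z alkene survives.

Step 3
Reactants: 4 (4Z)-4-methyl-6-(triethylsilyloxy)hex-4-enal
Product: 5 (4Z)-4-methyl-6-(triethylsilyloxy)hex-4-enal oxime
Conditions: NH2OH (50% aq.), EtOH, rt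
Reagents that add atoms: hydroxylamine NO
Why: Oxime condensation with free hydroxylamine under neutral conditions that spare the TES ether; the C=N geometry is irrelevant for the next step.

Step 4
Reactants: 6 (E)-crotonaldehyde + 7 methyl propiolate
Product: 8 methyl (4S,5E)-4-hydroxyhept-5-en-2-ynoate
Conditions: (R,R)-ProPhenol (10 mol%), Me2Zn (3 equiv), Ph3PO (20 mol%), toluene, 4 °C
Reagents that add atoms: none
Why: Trost ProPhenol dinuclear zinc-catalysed asymmetric alkynylation of an enal; 1,2-addition of the zinc propiolate to one enantioface sets C8 as S (this becomes R in the target through a priority change only).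

Step 5
Reactants: 8 methyl (4S,5E)-4-hydroxyhept-5-en-2-ynoate
Product: 9 methyl (2Z,4S,5E)-4-hydroxy-2-(hydroxymethyl)-3-iodohepta-2,5-dienoate
Conditions: MgI2 (1.3 equiv), (CH2O)n (1.5 equiv), CH2Cl2, 0 °C → rt
Reagents that add atoms: magnesium iodide [Mg+2].[I-].[I-]; formaldehyde (used as paraformaldehyde) C=O
Why: β-Iodo Morita–Baylis–Hillman (halo-aldol) reaction: iodide adds to C7 of the MgI2-activated ynoate and C11 is hydroxymethylated from the side away from the large iodine (net anti addition, as in the Z-selective hydroiodination of 2-alkynoates and the Z-selective propiolate halo-aldol), so iodine ends cis to CO2Me; any E isomer would lactonise onto the C8 hydroxyl and be removed by chromatography.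

Step 6
Reactants: 9 methyl (2Z,4S,5E)-4-hydroxy-2-(hydroxymethyl)-3-iodohepta-2,5-dienoate
Product: 10 methyl (2Z,4S,5E)-2-(acetoxymethyl)-4-hydroxy-3-iodohepta-2,5-dienoate
Conditions: AcCl (1.05 equiv), 2,4,6-collidine, CH2Cl2, −78 °C
Reagents that add atoms: acetyl chloride CC(Cl)=O
Why: Primary-selective acylation (acyl chloride with collidine at low temperature); the unhindered primary C13 hydroxyl reacts far faster than the secondary C8 hydroxyl next to the iodoalkene, and no stereocenter is touched.

Step 7
Reactants: 5 (4Z)-4-methyl-6-(triethylsilyloxy)hex-4-enal oxime + 10 methyl (2Z,4S,5E)-2-(acetoxymethyl)-4-hydroxy-3-iodohepta-2,5-dienoate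
Product: 13 isoxazoline alcohol methyl (2Z,4S)-2-(acetoxymethyl)-4-hydroxy-3-iodo-4-{(4R,5R)-4-methyl-3-[(3Z)-3-methyl-5-(triethylsilyloxy)pent-3-en-1-yl]-4,5-dihydroisoxazol-5-yl}but-2-enoate, via hydroximoyl chloride 11 (not isolated), via nitrile oxide 12 (not isolated)
Conditions: 5 (1.4 equiv), N-chlorosuccinimide, pyridine (cat.), CH2Cl2, 0 °C → rt; then 10, i-PrOMgBr (3 equiv, preformed from EtMgBr and i-PrOH), CH2Cl2, 0 °C → rt
Reagents that add atoms: none
Why: Kanemasa hydroxyl-directed nitrile oxide 1,3-dipolar cycloaddition: magnesium bridges the C8 alkoxide and the nitrile oxide oxygen, so oxygen goes to the proximal C9 and C1 to C10; suprafacial addition to the E alkene fixes the 9,10-anti (trans-4,5) relationship, and the chelated transition state with the iodoalkenyl group anti to the dipole gives the 8,9-syn adduct, which sets C9 (R) and C10 (S in the target) from C8. The tetrasubstituted iodo-enoate is not a dipolarophile, and the isoxazoline now masks the C1 ketone and the C9 hydroxyl.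

Step 8
Reactants: 13 isoxazoline alcohol
Product: 14 isoxazoline methacrylate methyl (2Z,4S)-2-(acetoxymethyl)-3-iodo-4-(2-methylprop-2-enoyloxy)-4-{(4R,5R)-4-methyl-3-[(3Z)-3-methyl-5-(triethylsilyloxy)pent-3-en-1-yl]-4,5-dihydroisoxazol-5-yl}but-2-enoate
Conditions: methacrylic anhydride, Et3N, DMAP (cat.), CH2Cl2, 0 °C → rt
Reagents that add atoms: methacrylic anhydride C=C(C)C(=O)OC(=O)C(C)=C
Why: DMAP-catalysed acylation of the only free hydroxyl; this is O-acylation without C–O cleavage, so C8 keeps its configuration.

Step 9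
Reactants: 14 isoxazoline methacrylate
Product: 15 seco (Z)-enal methyl (2Z,4S)-2-(acetoxymethyl)-3-iodo-4-(2-methylprop-2-enoyloxy)-4-{(4R,5R)-4-methyl-3-[(3Z)-3-methyl-5-oxopent-3-en-1-yl]-4,5-dihydroisoxazol-5-yl}but-2-enoate
Conditions: (COCl)2, DMSO, CH2Cl2, −78 °C; add 14, −78 → −40 °C; then Et3N, −78 → 0 °C
Reagents that add atoms: none
Why: Swern oxidation with in-flask cleavage of the primary TES ether by the chlorosulfonium salt (primary TES ethers are oxidised directly to aldehydes; esters, isoxazoline and vinyl iodide are inert), and the low temperature keeps the neral-type Z geometry.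

Step 10
Reactants: 15 seco (Z)-enal
Product: 17 bridged isoxazoline butenolide (ten-membered carbocycle with the 12,6-butenolide closed; C1=N–O–C9 bridge still in place; 6R), via macrocyclic hydroxy ester 16 (not isolated)
Conditions: CrCl2 (10 equiv), NiCl2 (5 mol%), DMSO/THF 3:1, rt, 2 mM (15 added over 12 h); sat. aq. NH4Cl work-up
Reagents that add atoms: none
Why: Intramolecular Nozaki–Hiyama–Kishi vinylation followed by lactonisation: zerovalent nickel (from NiCl2) inserts into the C7–iodine bond, transmetalation gives the trivalent chromium alkenyl, and 1,2-addition to the aldehyde (the C1 ketone is still masked) closes the C6–C7 bond of the ten-membered ring; the cis ester then captures the C6 alkoxide as the butenolide. C6 is set by the conformation of the bridged seco chain; attack on the Si face of the enal, which gives 6R, is what models suggest but is not guaranteed.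

Step 11
Reactants: 17 bridged isoxazoline butenolide
Product: 19 CNP0164859.1 ((4Z,6R,8R,9R,10S)-13-acetoxy-9-hydroxy-8-methacryloyloxy-1-oxogermacra-4,7(11)-dien-12,6-olide), via hydroxy imine 18 (not isolated)
Conditions: Mo(CO)6 (1.2 equiv), MeCN/H2O 15:1, 80 °C
Reagents that add atoms: water O
Why: Mo(CO)6-mediated reductive N–O cleavage of the isoxazoline (zerovalent molybdenum) and hydrolysis of the resulting β-hydroxy imine unveil the β-hydroxy ketone without touching the C=C bonds or the esters; C9 and C10 are not involved, and opening the bridge releases strain.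

**Compound list**

1 | nerol, (2Z)-3,7-dimethylocta-2,6-dien-1-ol | OC/C=C(/C)CCC=C(C)C | starting material
2 | neryl triethylsilyl ether | CC[Si](CC)(CC)OC/C=C(/C)CCC=C(C)C | intermediate
3 | secondary ozonide (1,2,4-trioxolane) at the 6,7-alkene of 2 | CC[Si](CC)(CC)OC/C=C(/C)CCC1OOC(C)(C)O1 | intermediate (not isolated)
4 | (4Z)-4-methyl-6-(triethylsilyloxy)hex-4-enal (C1–C6 and C15 of the target; CHO = C1) | CC[Si](CC)(CC)OC/C=C(/C)CCC=O | intermediate
5 | oxime of 4 | CC[Si](CC)(CC)OC/C=C(/C)CCC=NO | intermediate
6 | (E)-crotonaldehyde | C/C=C/C=O | starting material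
7 | methyl propiolate | C#CC(=O)OC | starting material
8 | methyl (4S,5E)-4-hydroxyhept-5-en-2-ynoate | COC(=O)C#C[C@@H](O)/C=C/C | intermediate
9 | methyl (2Z,4S,5E)-4-hydroxy-2-(hydroxymethyl)-3-iodohepta-2,5-dienoate (iodine cis to CO2Me) | COC(=O)/C(CO)=C(\I)[C@@H](O)/C=C/C | intermediate
10 | methyl (2Z,4S,5E)-2-(acetoxymethyl)-4-hydroxy-3-iodohepta-2,5-dienoate | COC(=O)/C(COC(C)=O)=C(\I)[C@@H](O)/C=C/C | intermediate
11 | hydroximoyl chloride from 5, (4Z)-N-hydroxy-4-methyl-6-(triethylsilyloxy)hex-4-enimidoyl chloride | CC[Si](CC)(CC)OC/C=C(/C)CCC(Cl)=NO | intermediate (not isolated)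
12 | nitrile oxide, (4Z)-4-methyl-6-(triethylsilyloxy)hex-4-enenitrile oxide | CC[Si](CC)(CC)OC/C=C(/C)CCC#[N+][O-] | intermediate (not isolated)
13 | isoxazoline alcohol; trans-4,5-disubstituted (4R,5R)-isoxazoline, carbinol S (target C8 R, C9 R, C10 S) | CC[Si](CC)(CC)OC/C=C(/C)CCC1=NO[C@H]([C@@H]1C)[C@H](O)/C(I)=C(\COC(C)=O)C(=O)OC | intermediate
14 | C8 methacrylate of 13 | CC[Si](CC)(CC)OC/C=C(/C)CCC1=NO[C@H]([C@@H]1C)[C@H](OC(=O)C(C)=C)/C(I)=C(\COC(C)=O)C(=O)OC | intermediate
15 | seco (Z)-enal (C6 aldehyde, C7 vinyl iodide) | O=C/C=C(/C)CCC1=NO[C@H]([C@@H]1C)[C@H](OC(=O)C(C)=C)/C(I)=C(\COC(C)=O)C(=O)OC | intermediate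
16 | macrocyclic (6R)-hydroxy methyl ester, ten-membered ring closed at C6–C7, lactone not yet formed | O[C@@H]1/C=C(/C)CCC2=NO[C@H]([C@@H]2C)[C@H](OC(=O)C(C)=C)/C1=C(\COC(C)=O)C(=O)OC | intermediate (not isolated)
17 | bridged isoxazoline butenolide (6R,8R,9R; C10 as in the target, descriptor R here by priority change) | C=C(C)C(=O)O[C@@H]1C2=C(COC(C)=O)C(=O)O[C@@H]2/C=C(/C)CCC3=NO[C@@H]1[C@@H]3C | intermediate
18 | β-hydroxy imine (C1=NH) of the target | C=C(C)C(=O)O[C@@H]1C2=C(COC(C)=O)C(=O)O[C@@H]2/C=C(/C)CCC(=N)[C@@H](C)[C@H]1O | intermediate (not isolated)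
19 | CNP0164859.1, (4Z,6R,8R,9R,10S)-13-acetoxy-9-hydroxy-8-methacryloyloxy-1-oxogermacra-4,7(11)-dien-12,6-olide | C=C(C)C(=O)O[C@@H]1C2=C(COC(C)=O)C(=O)O[C@@H]2/C=C(/C)CCC(=O)[C@@H](C)[C@H]1O | target

**Step count and risks**

Total step count: 11. Longest linear sequence: 8 (steps 1–3 and 7–11, or steps 4–11).

The three steps most likely to fail:

1. Step 10 (ring closure and lactonisation). The ring must close as a bridged bicycle, C6 selectivity rests on conformation only, and the vinyl metal carries a β-acyloxy group that could be lost. The fallback sets out from 15 and returns at 19. The isoxazoline of 15 is opened first with Mo(CO)6 in wet MeCN to give the open-chain β-hydroxy ketone iodo-enal F1. F1 is no longer bridged and can adopt the conformation of the natural ring; it is cyclised with CrCl2/NiCl2 at high dilution, relying on the preference of the trivalent chromium alkenyl for the aldehyde over the C1 ketone, and lactonisation then gives 19 directly.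

2. Step 5 (halo-aldol). The Z geometry of a tetrasubstituted iodo-enoate and the use of formaldehyde rest on analogy, and a cyclic formal of the diol is a possible side product. The fallback sets out from 8 and returns at 17; it postpones C13. Anti hydroiodination of 8 (NaI, AcOH, MeCN, 50 °C) gives the Z iodo-enoate F2 with secure geometry. F2 follows the operations of the main line: directed cycloaddition with 5 to the isoxazoline alcohol F3, methacrylation to the ester F4, Swern oxidation to the enal F5, and chromium-mediated ring closure with lactonisation to the C13-nor butenolide F6. The missing carbon is then added on the ring: iodination at C11 (I2, pyridine, CH2Cl2) gives the α-iodo butenolide F7, Stille coupling with Bu3SnCH2OH (Pd2(dba)3, AsPh3, CuI, zerovalent palladium) gives the 13-hydroxy butenolide F8, and acetylation (Ac2O, pyridine) gives 17.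

3. Step 9 (direct oxidation of the silyl ether). Cleavage of the TES group by the Swern reagent may be slow, and warming risks Z to E isomerisation of the enal. The fallback sets out from 14 and returns at 15. HF·pyridine in THF/pyridine at 0 °C removes the TES group to give the allylic alcohol F9, and MnO2 in CH2Cl2 then oxidises only this allylic alcohol to 15.

**Further compounds**

F1 | step 10 | open-chain β-hydroxy ketone iodo-enal (isoxazoline of 15 opened) | O=C/C=C(/C)CCC(=O)[C@@H](C)[C@@H](O)[C@H](OC(=O)C(C)=C)/C(I)=C(\COC(C)=O)C(=O)OC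
F2 | step 5 | methyl (2Z,4S,5E)-4-hydroxy-3-iodohepta-2,5-dienoate | COC(=O)/C=C(\I)[C@@H](O)/C=C/C
F3 | step 5 | isoxazoline alcohol lacking C13 | CC[Si](CC)(CC)OC/C=C(/C)CCC1=NO[C@H]([C@@H]1C)[C@H](O)/C(I)=C/C(=O)OC
F4 | step 5 | methacrylate of F3 | CC[Si](CC)(CC)OC/C=C(/C)CCC1=NO[C@H]([C@@H]1C)[C@H](OC(=O)C(C)=C)/C(I)=C/C(=O)OC
F5 | step 5 | seco (Z)-enal lacking C13 | O=C/C=C(/C)CCC1=NO[C@H]([C@@H]1C)[C@H](OC(=O)C(C)=C)/C(I)=C/C(=O)OC
F6 | step 5 | bridged isoxazoline butenolide lacking C13 (H at C11) | C=C(C)C(=O)O[C@@H]1C2=CC(=O)O[C@@H]2/C=C(/C)CCC3=NO[C@@H]1[C@@H]3C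
F7 | step 5 | 11-iodo butenolide | C=C(C)C(=O)O[C@@H]1C2=C(I)C(=O)O[C@@H]2/C=C(/C)CCC3=NO[C@@H]1[C@@H]3C
F8 | step 5 | 13-hydroxy butenolide (deacetyl 17) | C=C(C)C(=O)O[C@@H]1C2=C(CO)C(=O)O[C@@H]2/C=C(/C)CCC3=NO[C@@H]1[C@@H]3C
F9 | step 9 | allylic alcohol (desilylated 14) | OC/C=C(/C)CCC1=NO[C@H]([C@@H]1C)[C@H](OC(=O)C(C)=C)/C(I)=C(\COC(C)=O)C(=O)OC
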